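If the flask is followed by its rates alone, each interval between readings says how fast substrate goes and how fast target wears away, and amounts below are fractions of the substrate charged.

| flask | substrate | coupling partner | protic impurity | temperature | remark | time |
|---|---|---|---|---|---|---|
| ochre | 0.24 M | 0.084 M | 0.012 M | 29 °C | run made earlier |  |
| teal | 0.24 M | 0.34 M | 0.012 M | 37 °C | run made earlier |  |
| green | 0.24 M | 0.168 M | 0.018 M | 29 °C | run made earlier |  |
| autumn | 0.24 M | 0.168 M | 0.0120 M | 25 °C |  | 20 min |
| midnight | 0.24 M | 0.168 M | 0.0120 M | 40 °C |  | 5.0 min |

| run | time / min | target / % | substrate / % |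
|---|---|---|---|
| ochre | 2.50 | 20.3 | 75.9 |
| ochre | 5.00 | 25.9 | 64.8 |
| ochre | 6.00 | 25.7 | 62.2 |
| ochre | 10.0 | 23.3 | 56.6 |
| ochre | 12.0 | 21.8 | 55.2 |
| ochre | 15.0 | 19.3 | 52.7 |
| teal | 1.33 | 39.6 | 52.9 |
| teal | 3.00 | 53.5 | 29.6 |
| teal | 6.00 | 60.2 | 13.3 |
| teal | 8.00 | 60.1 | 8.4 |
| green | 1.33 | 19.1 | 79.0 |
| green | 4.00 | 35.7 | 56.4 |
| green | 8.00 | 42.4 | 37.5 |
| green | 12.0 | 43.3 | 28.5 |
| green | 15.0 | 43.0 | 23.2 |

(standard deviation of a reading: 0.5 percentage points)

1. which one finishes higher in amount of target, in percent of the substrate charged ("neither" within 2 percentage points) (autumn / midnight / neither)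
2. amount of target at the end, in percent of the substrate charged, autumn
3. amount of target at the end, in percent of the substrate charged, midnight



1. In green, substrate falls at 0.158 min⁻¹ up to the first reading but at 0.0177 min⁻¹ over the last interval, a slowing by a factor of 8.94. The fall of substrate itself gives a factor of 3.46 if the loss is proportional to it, which leaves a factor of 2.58 that this reckoning tentatively puts on the fall of coupling partner.

2. Target meanwhile wears away by meeting substrate, and what is missing from the balance counts two substrate units per event. Its rate over substrate times target reads 0.0761 min⁻¹ in green and 0.150 min⁻¹ in teal, a factor of 1.96 for the step from 29 °C to 37 °C.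

3. With that factor held constant per degree, the half-life of target against the full substrate charge is 12.8 min in autumn and 3.60 min in midnight.

4. Run time over that half-life gives 1.57 for autumn and 1.39 for midnight; this ratio is the wear count.

5. Green's readings at 8.00 min and 15.0 min have wear counts of 0.879 and 1.65, and target there reads 42.4 % and 43.0 %, level within a scatter of 0.5 percentage points per reading. Both new flasks lie inside that span. Assuming that the making of target warms alike, and passing over the fact that green holds more protic impurity, 0.018 M against 0.0120 M, this reckoning puts both new flasks near 43.3 %, with neither ahead.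

6. The forecast differs: autumn ahead, with autumn at 51 % (45 % to 57 %) and midnight at 34 % (28 % to 41 %), on the ground that “cool favours selectivity”.

7. Autumn gives 44.5 % and midnight 44.4 %, so the answer is neither.

    substrate + coupling partner → target, rate k1*[substrate]^1.5*[coupling partner]^0.5 (k = 0.0110 M⁻¹ s⁻¹, Ea = 71.0 kJ mol⁻¹)
    substrate + target → side product (k = 0.00340 M⁻¹ s⁻¹, Ea = 72.0 kJ mol⁻¹)
    coupling partner + protic impurity → quenched reagent (k = 0.0280 M⁻¹ s⁻¹, Ea = 58.0 kJ mol⁻¹)
    (constants at 25 °C)

In midnight, with its wear count of 1.39, target is made 5.85 times faster than it is used up at 0.879 min, and by 5.00 min that ratio has come down to 0.926, with substrate at 25.2 %, the 25.2 % that autumn holds at 20.0 min. The neighbouring midnight flask charged with 0.096 M of substrate has its half-life stretched in proportion, a wear count of 0.556, and ends with 55.0 % of target and side product at 14.3 % of its substrate, less than the 30.4 % of midnight.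

The runs are calculated on assumed constants; scatter was added.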